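**Retrosynthetic overview**
- C2–Ph bond and the only stereocentre are made last, by ligand-controlled Pd-catalysed conjugate addition of phenylboronic acid to a 6,8-dibenzylated 5,7-dihydroxychromone, so nothing afterwards can racemise C2 or scramble C6/C8.
- C6–CH2 and C8–CH2 bonds: two o-quinone-methide C-alkylations of 5,7-dihydroxychromone, C6 first (salicyl alcohol), then C8 (trimeric salicyl alcohol).
- Trimer side chain: two iterations of tosylhydrazone/boronic acid reductive coupling (salicylaldehyde + a 3-formyl-4-hydroxyphenyl boronic acid, the formyl group being the masked next benzylic carbon), then reduction.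
- Chromone core: both rings are built in one operation from a 6-(acylmethyl)-4-hydroxy-2-pyrone (triacetic acid lactone + methyl 3,3-dimethoxypropanoate) by ring opening, Claisen aromatisation and pyrone closure.
- Ring order: benzene ring A, then γ-pyrone ring C in the same pot; ring C is reduced to the flavanone in the last step; the phenyl and four phenol rings are bought.

Assumption: (3-formyl-4-hydroxyphenyl)boronic acid is taken as a purchasable catalogue building block; the (R)-t-BuPyOx ligand is assumed to give the (2S)-flavanone, by analogy with the (S)-ligand giving (R)-products.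

**Step 1**
Reactants: 1 4-hydroxy-6-methyl-2H-pyran-2-one (triacetic acid lactone); 2 methyl 3,3-dimethoxypropanoate
Product: 4 6-(4,4-dimethoxy-2-oxobutyl)-4-hydroxy-2H-pyran-2-one, via dilithio triacetic lactone dianion 3 (not isolated)
Conditions: 1 (2.0 equiv), LDA (4.1 equiv), THF–DMPU, −78 → 0 °C; then 2 (1.0 equiv), −78 → 0 °C; cold 1 M HCl
Reagents that add atoms: none
Why: Claisen-type C-acylation of a polycarbonyl dianion (Harris/Huckin–Weiler dianion chemistry): the exocyclic C6-methyl carbanion of 3 is the most nucleophilic site and attacks the ester carbonyl, while the second equivalent of dianion deprotonates the acidic product and stops over-addition.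

**Step 2 (key step)**
Reactants: 4 6-(4,4-dimethoxy-2-oxobutyl)-4-hydroxy-2H-pyran-2-one
Product: 7 5,7-dihydroxy-4H-chromen-4-one, via triketo ester 5 (not isolated), via acylphloroglucinol acetal 6 (not isolated)
Conditions: Mg(OMe)2 (4 equiv), MeOH, reflux, 12 h; then 3 M HCl, 60 °C, 1 h (one pot)
Reagents that add atoms: none
Why: Biomimetic polyketide cascade: methoxide opens the pyrone to Mg-chelated triketo ester 5, whose doubly activated C6 carbanion closes onto the ester by intramolecular Claisen (Dieckmann-type) condensation and aromatises to ring A in 6 (the Mg(OMe)2 lactone-to-acylphloroglucinol conversion is known for tetraacetic acid lactone), and an ortho-phenol then condenses with the masked β-aldehyde, losing two MeOH, to close the γ-pyrone ring C (standard β-keto-acetal chromone closure).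

**Step 3**
Reactants: 7 5,7-dihydroxy-4H-chromen-4-one; 8 2-(hydroxymethyl)phenol (salicyl alcohol)
Product: 10 5,7-dihydroxy-6-[(2-hydroxyphenyl)methyl]-4H-chromen-4-one, via o-quinone methide 9 (not isolated)
Conditions: ZnCl2 (2 equiv), 1,4-dioxane, 90 °C, slow addition of 8 (1.05 equiv)
Reagents that add atoms: none
Why: ZnCl2 ionises 8 to o-quinone methide 9, which C-alkylates the phloroglucinol-type ring (Friedel–Crafts/Michael-type o-QM benzylation); Zn(II) held in the 5-OH/4-C=O chelate should deliver it to the flanking carbon C6 (the same ortho-direction by the chelated 5-OH that makes electrophilic substitution of 5-hydroxychromones C6-selective), and limiting 8 keeps C8 free.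

**Step 4**
Reactants: 11 2-hydroxybenzaldehyde (salicylaldehyde); 12 (3-formyl-4-hydroxyphenyl)boronic acid
Product: 14 2-hydroxy-5-[(2-hydroxyphenyl)methyl]benzaldehyde, via salicylaldehyde N-tosylhydrazone 13 (not isolated)
Conditions: TsNHNH2 (1.0 equiv), 1,4-dioxane, 80 °C, 1 h; then 12 (1.5 equiv), K2CO3 (3 equiv), 110 °C; 1 M HCl work-up
Reagents that add atoms: none
Why: Barluenga–Valdés metal-free reductive coupling: base converts 13 (fully formed before 12 is added) with loss of sulfinate and N2 into a carbenoid carbon that takes the aryl group from boron by 1,2-shift, and protodeboronation leaves a CH2 fixed ortho to one OH and para to the other, the formyl group of 12 surviving as the masked next benzylic carbon.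

**Step 5**
Reactants: 14 2-hydroxy-5-[(2-hydroxyphenyl)methyl]benzaldehyde; 12 (3-formyl-4-hydroxyphenyl)boronic acid
Product: 16 2-hydroxy-5-({2-hydroxy-5-[(2-hydroxyphenyl)methyl]phenyl}methyl)benzaldehyde, via dimer N-tosylhydrazone 15 (not isolated)
Conditions: TsNHNH2 (1.0 equiv), 1,4-dioxane, 80 °C, 1 h; then 12 (1.5 equiv), K2CO3 (4 equiv), 110 °C; 1 M HCl work-up
Reagents that add atoms: none
Why: Second iteration of the same Barluenga–Valdés reductive coupling, again joining the former aldehyde carbon (ortho to OH) to the boron-bearing carbon (para to OH), which gives the ortho,para-linked triphenol regiospecifically.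

**Step 6**
Reactants: 16 2-hydroxy-5-({2-hydroxy-5-[(2-hydroxyphenyl)methyl]phenyl}methyl)benzaldehyde
Product: 17 2-(hydroxymethyl)-4-({2-hydroxy-5-[(2-hydroxyphenyl)methyl]phenyl}methyl)phenol
Conditions: NaBH4, MeOH–THF, 0 °C; aq NH4Cl
Reagents that add atoms: none
Why: NaBH4 reduction of the aryl aldehyde to the salicyl alcohol; phenols and diarylmethane CH2 groups are inert and the near-neutral work-up avoids premature o-quinone methide formation.

**Step 7**
Reactants: 10 5,7-dihydroxy-6-[(2-hydroxyphenyl)methyl]-4H-chromen-4-one; 17 2-(hydroxymethyl)-4-({2-hydroxy-5-[(2-hydroxyphenyl)methyl]phenyl}methyl)phenol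
Product: 19 5,7-dihydroxy-6-[(2-hydroxyphenyl)methyl]-8-{[2-hydroxy-5-({2-hydroxy-5-[(2-hydroxyphenyl)methyl]phenyl}methyl)phenyl]methyl}-4H-chromen-4-one, via trimer o-quinone methide 18 (not isolated)
Conditions: ZnCl2 (2 equiv), 1,4-dioxane, 90 °C, slow addition of 17 (1.2 equiv)
Reagents that add atoms: none
Why: Same ZnCl2 o-quinone-methide Friedel–Crafts alkylation: 17 ionises to 18, which is captured by C8, the only unsubstituted and by far the most nucleophilic (phloroglucinol-type) carbon of 10, slow addition keeping 18 from alkylating its own phenol rings.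

**Step 8**
Reactants: 19 the 6,8-dibenzylated 5,7-dihydroxychromone; 20 phenylboronic acid
Product: 21 Sarmentosumin A, (2S)-5,7-dihydroxy-6-[(2-hydroxyphenyl)methyl]-8-{[2-hydroxy-5-({2-hydroxy-5-[(2-hydroxyphenyl)methyl]phenyl}methyl)phenyl]methyl}-2-phenyl-2,3-dihydro-4H-chromen-4-one
Conditions: Pd(OCOCF3)2 (10 mol %), (R)-t-BuPyOx (12 mol %), NH4PF6 (30 mol %), H2O (5 equiv), 20 (3 equiv), ClCH2CH2Cl–THF, 50 °C
Reagents that add atoms: none
Why: Pd(II)/pyridine-oxazoline-catalysed asymmetric conjugate addition of an arylboronic acid to a chromone (Stoltz-type): the cationic (PyOx)Pd–Ph adds across C2=C3 on the face selected by the tert-butyl oxazoline, the (R)-ligand giving the (2S) centre, and the Pd enolate is protonated by water under mildly acidic, air- and phenol-tolerant conditions that cannot open the flavanone.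

**Compound list**
1 | 4-hydroxy-6-methyl-2H-pyran-2-one (triacetic acid lactone) | Cc1cc(O)cc(=O)o1 | starting material
2 | methyl 3,3-dimethoxypropanoate | COC(=O)CC(OC)OC | starting material
3 | dilithio triacetic lactone dianion (not isolated) | [Li+].[Li+].[CH2-]c1cc([O-])cc(=O)o1 | intermediate
4 | 6-(4,4-dimethoxy-2-oxobutyl)-4-hydroxy-2H-pyran-2-one | COC(OC)CC(=O)Cc1cc(O)cc(=O)o1 | intermediate
5 | methyl 9,9-dimethoxy-3,5,7-trioxononanoate (triketo ester, not isolated) | COC(=O)CC(=O)CC(=O)CC(=O)CC(OC)OC | intermediate
6 | 3,3-dimethoxy-1-(2,4,6-trihydroxyphenyl)propan-1-one (acylphloroglucinol acetal, not isolated) | COC(OC)CC(=O)c1c(O)cc(O)cc1O | intermediate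
7 | 5,7-dihydroxy-4H-chromen-4-one | O=c1ccoc2cc(O)cc(O)c12 | intermediate
8 | 2-(hydroxymethyl)phenol (salicyl alcohol) | OCc1ccccc1O | starting material
9 | 6-methylidenecyclohexa-2,4-dien-1-one (o-quinone methide, not isolated) | C=C1C=CC=CC1=O | intermediate
10 | 5,7-dihydroxy-6-[(2-hydroxyphenyl)methyl]-4H-chromen-4-one | O=c1ccoc2cc(O)c(Cc3ccccc3O)c(O)c12 | intermediate
11 | 2-hydroxybenzaldehyde (salicylaldehyde) | O=Cc1ccccc1O | starting material
12 | (3-formyl-4-hydroxyphenyl)boronic acid | O=Cc1cc(B(O)O)ccc1O | starting material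
13 | salicylaldehyde N-tosylhydrazone (not isolated) | Cc1ccc(cc1)S(=O)(=O)N/N=C/c1ccccc1O | intermediate
14 | 2-hydroxy-5-[(2-hydroxyphenyl)methyl]benzaldehyde | O=Cc1cc(Cc2ccccc2O)ccc1O | intermediate
15 | N-tosylhydrazone of 14 (dimer N-tosylhydrazone, not isolated) | Cc1ccc(cc1)S(=O)(=O)N/N=C/c1cc(Cc2ccccc2O)ccc1O | intermediate
16 | 2-hydroxy-5-({2-hydroxy-5-[(2-hydroxyphenyl)methyl]phenyl}methyl)benzaldehyde | O=Cc1cc(Cc2cc(Cc3ccccc3O)ccc2O)ccc1O | intermediate
17 | 2-(hydroxymethyl)-4-({2-hydroxy-5-[(2-hydroxyphenyl)methyl]phenyl}methyl)phenol | OCc1cc(Cc2cc(Cc3ccccc3O)ccc2O)ccc1O | intermediate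
18 | 4-({2-hydroxy-5-[(2-hydroxyphenyl)methyl]phenyl}methyl)-6-methylidenecyclohexa-2,4-dien-1-one (trimer o-quinone methide, not isolated) | C=C1C=C(Cc2cc(Cc3ccccc3O)ccc2O)C=CC1=O | intermediate
19 | 5,7-dihydroxy-6-[(2-hydroxyphenyl)methyl]-8-{[2-hydroxy-5-({2-hydroxy-5-[(2-hydroxyphenyl)methyl]phenyl}methyl)phenyl]methyl}-4H-chromen-4-one | O=c1ccoc2c(Cc3cc(Cc4cc(Cc5ccccc5O)ccc4O)ccc3O)c(O)c(Cc3ccccc3O)c(O)c12 | intermediate
20 | phenylboronic acid | OB(O)c1ccccc1 | starting material
21 | Sarmentosumin A, (2S)-configured | O=C1C[C@@H](c2ccccc2)Oc2c(Cc3cc(Cc4cc(Cc5ccccc5O)ccc4O)ccc3O)c(O)c(Cc3ccccc3O)c(O)c21 | target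

**Totals**
Total step count: 8. Longest linear sequence: 5 steps (1 → 2 → 3 → 7 → 8, or 4 → 5 → 6 → 7 → 8).

**Three steps most likely to fail**

Step 8 (asymmetric phenyl addition to the hindered hexaphenolic chromone 19): conversion or ee may be poor. The fallback sets the stereocentre early instead: it sets out from 7 and comes back at 21. The same Pd/(R)-t-BuPyOx addition of 20 is run on the small parent chromone 7 to give (S)-pinocembrin F1. The two ZnCl2 o-quinone-methide alkylations are then done on the flavanone, first with 8 to give (S)-6-(2-hydroxybenzyl)pinocembrin F2, then with 17 to give 21. The cost is that C2 must survive two Lewis-acidic steps, so these are held at ≤70 °C and the ee is checked after each.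

Step 3 (C6-selective mono-benzylation of 7): the C6/C8 preference rests on a chelation argument, and C8 attack or 6,8-dialkylation may compete. The fallback imposes the regiochemistry with a protecting group: it sets out from 7 and comes back at 10. The non-chelated, more acidic 7-OH is silylated selectively (TIPSCl, imidazole, DMF) to give 5-hydroxy-7-(triisopropylsilyloxy)-4H-chromen-4-one F3. The chelated 5-OH is then the only free phenol, so Zn-templated alkylation with 8 can only be delivered ortho to it, giving 5-hydroxy-6-(2-hydroxybenzyl)-7-(triisopropylsilyloxy)-4H-chromen-4-one F4. HF·pyridine removes the silyl group and returns 10.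

Step 5 (second tosylhydrazone/boronic acid coupling, in the presence of two free phenols and a formyl-bearing boronic acid): carbene O–H insertion or protodeboronation of 12 may dominate. The fallback replaces diazo chemistry by palladium C–O activation: it sets out from 14 and comes back at 16. NaBH4 reduces 14 to 2-(hydroxymethyl)-4-(2-hydroxybenzyl)phenol F5. F5 is then coupled with 12 under base-free Pd(PPh3)4 catalysis in dioxane at 90 °C (direct Suzuki–Miyaura arylation of the benzylic C–OH, activated as its cyclic salicyl boronate) to give 16. If step 4 failed for the same reason, the same coupling from commercial 8 and 12 would give 14 without any new compound.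

**Further compounds**
F1 | step 8 | (S)-pinocembrin, (2S)-5,7-dihydroxy-2-phenyl-2,3-dihydro-4H-chromen-4-one | O=C1C[C@@H](c2ccccc2)Oc2cc(O)cc(O)c21
F2 | step 8 | (2S)-5,7-dihydroxy-6-[(2-hydroxyphenyl)methyl]-2-phenyl-2,3-dihydro-4H-chromen-4-one | O=C1C[C@@H](c2ccccc2)Oc2cc(O)c(Cc3ccccc3O)c(O)c21
F3 | step 3 | 5-hydroxy-7-(triisopropylsilyloxy)-4H-chromen-4-one | O=c1ccoc2cc(O[Si](C(C)C)(C(C)C)C(C)C)cc(O)c12
F4 | step 3 | 5-hydroxy-6-[(2-hydroxyphenyl)methyl]-7-(triisopropylsilyloxy)-4H-chromen-4-one | O=c1ccoc2cc(O[Si](C(C)C)(C(C)C)C(C)C)c(Cc3ccccc3O)c(O)c12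
F5 | step 5 | 2-(hydroxymethyl)-4-[(2-hydroxyphenyl)methyl]phenol | OCc1cc(Cc2ccccc2O)ccc1O
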